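**Strategy.** The route rests on disconnecting C6–C7 of the saturated ring (naphthalene numbering: C5 carries CH2OAc, C8 the side chain). C6 and C7 are bare methylenes, each flanked by a benzylic stereocentre, and C5 bears only H, CH2O and C6, so it can be created from an aryl-C(=CH2)CH2OSi alkene. In one operation a chiral copper hydride adds across that alkene, fixing C5 under ligand control, and the resulting CH2–Cu displaces a bromide on C7 to close the ring. The precursor is a tetrasubstituted benzoate carrying the 2-arylallyl silyl ether beside a 1-bromo-3,7-dimethyloct-6-en-2-yl arm, whose C2′ stereocentre is bought as (S)-citronellal and whose C8 is set by catalytic α-arylation.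

Key step: step 7

Assumption: the sense of induction of the imidazolidinone (step 3) and of DTBM-SEGPHOS (step 7) is taken from the usual face-shielding models; should either prove opposite, the antipodal catalyst is used. Compounds 1, 4 and 7 are taken as purchased.

Step 1
Reactants: 1 methyl 4-hydroxy-3-iodo-5-methoxybenzoate
Product: 2 methyl 3-iodo-5-methoxy-4-[(trifluoromethylsulfonyl)oxy]benzoate
Conditions: Tf2O, pyridine, CH2Cl2, 0 °C to rt
Reagents that add atoms: triflic anhydride, O=S(=O)(OS(=O)(=O)C(F)(F)F)C(F)(F)F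
Why: O-sulfonylation of the phenol masks the oxygen against the oxidant of step 2 and turns the future C4a position into a cross-coupling handle.

Step 2
Reactants: 2 methyl 3-iodo-5-methoxy-4-[(trifluoromethylsulfonyl)oxy]benzoate
Product: 3 aryl(mesityl)iodonium triflate
Conditions: mCPBA, TfOH, CH2Cl2, 0 °C to rt; then mesitylene, 0 °C to rt
Reagents that add atoms: mesitylene, Cc1cc(C)cc(C)c1; triflic acid, OS(=O)(=O)C(F)(F)F
Why: One-pot diaryliodonium synthesis (oxidation of the aryl iodide to trivalent iodine, then electrophilic substitution of mesitylene); the doubly ortho-substituted mesityl group serves as the non-transferred ligand.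

Step 3
Reactants: 3 aryl(mesityl)iodonium triflate; 4 (S)-citronellal
Product: 6 methyl 3-[(2S,3S)-1-hydroxy-3,7-dimethyloct-6-en-2-yl]-5-methoxy-4-[(trifluoromethylsulfonyl)oxy]benzoate, via aldehyde 5 (not isolated)
Conditions: CuBr (10 mol%), (5R)-5-benzyl-2,2,3-trimethylimidazolidin-4-one·TCA (20 mol%), NaHCO3, toluene/Et2O, 23 °C; then NaBH4, MeOH, 0 °C
Reagents that add atoms: none
Why: Organocatalytic enamine α-arylation of an aldehyde with a diaryliodonium salt under copper catalysis (MacMillan type): the aryl–copper species (trivalent copper) should attack the Re face of the (E)-enamine left open by the catalyst benzyl group, setting the future C8 as S by catalyst control beside the purchased C2′ centre, and immediate borohydride reduction removes the epimerisable α-aryl aldehyde.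

Step 4
Reactants: 7 tert-butyldimethyl(prop-2-yn-1-yloxy)silane
Product: 8 tert-butyldimethyl{[2-(4,4,5,5-tetramethyl-1,3,2-dioxaborolan-2-yl)prop-2-en-1-yl]oxy}silane
Conditions: B2pin2, CuCl (5 mol%), SIMes·HCl (5 mol%), NaOtBu (cat.), MeOH, THF, −50 °C to rt
Reagents that add atoms: bis(pinacolato)diboron, CC1(C)OB(OC1(C)C)B1OC(C)(C)C(C)(C)O1
Why: NHC–copper-catalysed protoboration of a terminal propargylic ether, in which the N-aryl carbene ligand and the propargylic oxygen direct boron to the internal carbon and give the 1,1-disubstituted alkenyl boronate.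

Step 5
Reactants: 6 methyl 3-[(2S,3S)-1-hydroxy-3,7-dimethyloct-6-en-2-yl]-5-methoxy-4-[(trifluoromethylsulfonyl)oxy]benzoate; 8 alkenyl pinacol boronate
Product: 9 methyl 4-{3-[(tert-butyldimethylsilyl)oxy]prop-1-en-2-yl}-3-[(2S,3S)-1-hydroxy-3,7-dimethyloct-6-en-2-yl]-5-methoxybenzoate
Conditions: Pd(OAc)2 (5 mol%), SPhos (10 mol%), K3PO4, THF/H2O, 60 °C
Reagents that add atoms: none
Why: Suzuki–Miyaura coupling of the di-ortho-substituted aryl triflate with the alkenyl boronate, for which a bulky biaryl phosphine is the standard answer; ester, silyl ether, free alcohol and both stereocentres are not touched.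

Step 6
Reactants: 9 methyl 4-{3-[(tert-butyldimethylsilyl)oxy]prop-1-en-2-yl}-3-[(2S,3S)-1-hydroxy-3,7-dimethyloct-6-en-2-yl]-5-methoxybenzoate
Product: 10 methyl 3-[(2S,3S)-1-bromo-3,7-dimethyloct-6-en-2-yl]-4-{3-[(tert-butyldimethylsilyl)oxy]prop-1-en-2-yl}-5-methoxybenzoate
Conditions: CBr4, PPh3, 2,6-lutidine, CH2Cl2, 0 °C
Reagents that add atoms: carbon tetrabromide, BrC(Br)(Br)Br
Why: Appel reaction converts the primary alcohol into the bromide at a CH2 carbon, so no stereocentre is involved, and the buffered conditions spare the silyl ether and both alkenes.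

Step 7
Reactants: 10 methyl 3-[(2S,3S)-1-bromo-3,7-dimethyloct-6-en-2-yl]-4-{3-[(tert-butyldimethylsilyl)oxy]prop-1-en-2-yl}-5-methoxybenzoate
Product: 12 methyl (5R,8S)-5-{[(tert-butyldimethylsilyl)oxy]methyl}-4-methoxy-8-[(2S)-6-methylhept-5-en-2-yl]-5,6,7,8-tetrahydronaphthalene-2-carboxylate, via alkylcopper 11 (not isolated)
Conditions: Cu(OAc)2 (5 mol%), (R)-DTBM-SEGPHOS (6 mol%), (MeO)2MeSiH, LiOMe, THF, 40 °C
Reagents that add atoms: none
Why: Proposed new method: L*CuH (from Cu(OAc)2, the bisphosphine and the silane) is expected to add syn across the 1,1-disubstituted alkene with copper at the unsubstituted terminus (C6) and hydride at C5, after which the primary alkylcopper 11, activated by methoxide, displaces the primary bromide on C7 in an SN2 manner and LiOMe with silane regenerates the hydride. The closest known reaction types are the CuH-catalysed enantioselective intramolecular hydroalkylation of bromide-tethered styrenes (benzylic copper as nucleophile) and the CuH-catalysed anti-Markovnikov hydroamination of 1,1-disubstituted alkenes (same hydrocupration regiochemistry and β-stereocentre); their combination in one substrate is untested. The six-membered carbocycle closes by 6-exo-tet attack of C6–Cu on C7–Br. The new stereocentre C5 (R) is fixed in the hydrocupration by the ligand (hydride to the Si face of the alkene carbon, priorities CH2OSi > aryl > CH2), independently of the remote C8 and C2′ centres, which cannot epimerise under these conditions, so the 5,8-trans relationship follows from two catalyst-controlled events. The step needs anti-Markovnikov regiochemistry, hydrocupration faster than reduction of the C–Br bond, and no β-elimination: the di-ortho-substituted aryl ring is twisted out of conjugation so copper goes to the CH2 terminus, the β-branched bromide is slow toward intermolecular hydride, and the silyloxy group sits γ to copper where it cannot be expelled.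

Step 8
Reactants: 12 methyl (5R,8S)-5-{[(tert-butyldimethylsilyl)oxy]methyl}-4-methoxy-8-[(2S)-6-methylhept-5-en-2-yl]-5,6,7,8-tetrahydronaphthalene-2-carboxylate
Product: 14 (5R,8S)-4-hydroxy-5-(hydroxymethyl)-8-[(2S)-6-methylhept-5-en-2-yl]-5,6,7,8-tetrahydronaphthalene-2-carboxylic acid, via silyl ether acid 13 (not isolated)
Conditions: NaSEt, DMF, 130 °C; then 2 M HCl, THF, rt
Reagents that add atoms: none
Why: Thiolate SN2 demethylation cleaves both the aryl methyl ether and the methyl ester at the methyl carbon without acid or Lewis acid (the trisubstituted alkene is spared), and the mild acidic quench hydrolyses the primary silyl ether.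

Step 9
Reactants: 14 (5R,8S)-4-hydroxy-5-(hydroxymethyl)-8-[(2S)-6-methylhept-5-en-2-yl]-5,6,7,8-tetrahydronaphthalene-2-carboxylic acid
Product: 15 (5R,8S)-4-acetoxy-5-(acetoxymethyl)-8-[(2S)-6-methylhept-5-en-2-yl]-5,6,7,8-tetrahydronaphthalene-2-carboxylic acid
Conditions: Ac2O, pyridine, DMAP (cat.), CH2Cl2, rt; then H2O, THF, rt
Reagents that add atoms: acetic anhydride, CC(=O)OC(C)=O
Why: DMAP-catalysed acylation esterifies the phenol and the primary alcohol, and the mixed anhydride formed at the carboxyl group is hydrolysed by the aqueous treatment while the aryl and alkyl acetates remain.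

**Compound list**

1 | methyl 4-hydroxy-3-iodo-5-methoxybenzoate (methyl 5-iodovanillate) | COC(=O)c1cc(I)c(O)c(OC)c1 | starting material
2 | methyl 3-iodo-5-methoxy-4-[(trifluoromethylsulfonyl)oxy]benzoate | COC(=O)c1cc(I)c(OS(=O)(=O)C(F)(F)F)c(OC)c1 | intermediate
3 | {3-methoxy-5-(methoxycarbonyl)-2-[(trifluoromethylsulfonyl)oxy]phenyl}(2,4,6-trimethylphenyl)iodonium triflate | COC(=O)c1cc([I+]c2c(C)cc(C)cc2C)c(OS(=O)(=O)C(F)(F)F)c(OC)c1.[O-]S(=O)(=O)C(F)(F)F | intermediate
4 | (S)-citronellal, (3S)-3,7-dimethyloct-6-enal | O=CC[C@@H](C)CCC=C(C)C | starting material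
5 | methyl 3-[(2S,3S)-3,7-dimethyl-1-oxooct-6-en-2-yl]-5-methoxy-4-[(trifluoromethylsulfonyl)oxy]benzoate | O=C[C@@H]([C@@H](C)CCC=C(C)C)c1cc(C(=O)OC)cc(OC)c1OS(=O)(=O)C(F)(F)F | intermediate
6 | methyl 3-[(2S,3S)-1-hydroxy-3,7-dimethyloct-6-en-2-yl]-5-methoxy-4-[(trifluoromethylsulfonyl)oxy]benzoate | OC[C@@H]([C@@H](C)CCC=C(C)C)c1cc(C(=O)OC)cc(OC)c1OS(=O)(=O)C(F)(F)F | intermediate
7 | tert-butyldimethyl(prop-2-yn-1-yloxy)silane | C#CCO[Si](C)(C)C(C)(C)C | starting material
8 | tert-butyldimethyl{[2-(4,4,5,5-tetramethyl-1,3,2-dioxaborolan-2-yl)prop-2-en-1-yl]oxy}silane | CC(C)(C)[Si](C)(C)OCC(=C)B1OC(C)(C)C(C)(C)O1 | intermediate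
9 | methyl 4-{3-[(tert-butyldimethylsilyl)oxy]prop-1-en-2-yl}-3-[(2S,3S)-1-hydroxy-3,7-dimethyloct-6-en-2-yl]-5-methoxybenzoate | OC[C@@H]([C@@H](C)CCC=C(C)C)c1cc(C(=O)OC)cc(OC)c1C(=C)CO[Si](C)(C)C(C)(C)C | intermediate
10 | methyl 3-[(2S,3S)-1-bromo-3,7-dimethyloct-6-en-2-yl]-4-{3-[(tert-butyldimethylsilyl)oxy]prop-1-en-2-yl}-5-methoxybenzoate | BrC[C@@H]([C@@H](C)CCC=C(C)C)c1cc(C(=O)OC)cc(OC)c1C(=C)CO[Si](C)(C)C(C)(C)C | intermediate
11 | primary alkylcopper, methyl 3-[(2S,3S)-1-bromo-3,7-dimethyloct-6-en-2-yl]-4-[(2R)-1-[(tert-butyldimethylsilyl)oxy]-3-cupriopropan-2-yl]-5-methoxybenzoate (bisphosphine on copper omitted) | CC(C)(C)[Si](C)(C)OC[C@H](C[Cu])c1c(OC)cc(C(=O)OC)cc1[C@@H](CBr)[C@@H](C)CCC=C(C)C | intermediate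
12 | methyl (5R,8S)-5-{[(tert-butyldimethylsilyl)oxy]methyl}-4-methoxy-8-[(2S)-6-methylhept-5-en-2-yl]-5,6,7,8-tetrahydronaphthalene-2-carboxylate | CC(C)(C)[Si](C)(C)OC[C@@H]1CC[C@@H]([C@@H](C)CCC=C(C)C)c2cc(C(=O)OC)cc(OC)c21 | intermediate
13 | (5R,8S)-5-{[(tert-butyldimethylsilyl)oxy]methyl}-4-hydroxy-8-[(2S)-6-methylhept-5-en-2-yl]-5,6,7,8-tetrahydronaphthalene-2-carboxylic acid | CC(C)(C)[Si](C)(C)OC[C@@H]1CC[C@@H]([C@@H](C)CCC=C(C)C)c2cc(C(=O)O)cc(O)c21 | intermediate
14 | (5R,8S)-4-hydroxy-5-(hydroxymethyl)-8-[(2S)-6-methylhept-5-en-2-yl]-5,6,7,8-tetrahydronaphthalene-2-carboxylic acid | OC[C@@H]1CC[C@@H]([C@@H](C)CCC=C(C)C)c2cc(C(=O)O)cc(O)c21 | intermediate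
15 | (5R,8S)-4-acetoxy-5-(acetoxymethyl)-8-[(2S)-6-methylhept-5-en-2-yl]-5,6,7,8-tetrahydronaphthalene-2-carboxylic acid (CNP0223972.1) | CC(=O)OC[C@@H]1CC[C@@H]([C@@H](C)CCC=C(C)C)c2cc(C(=O)O)cc(OC(C)=O)c21 | target

**Step count.** Total: 9 steps. Longest linear sequence: 8 steps (1, 2, 3, 5, 6, 7, 8, 9); step 4 is a one-step side branch.

**Steps most likely to fail**

Step 7 (proposed new method). Hydrocupration of the hindered alkene may be slow, so that reduction of the C–Br bond by the copper hydride takes over, or the ligand may discriminate the alkene faces poorly. The fallback uses known chemistry and sets out from 9. NHC–copper-catalysed enantioselective protoboration of the 1,1-disubstituted alkene (CuCl, chiral imidazolinium salt, NaOtBu, B2pin2, MeOH, THF) followed by oxidation (NaBO3·4H2O) should give methyl 4-{(2S)-1-[(tert-butyldimethylsilyl)oxy]-3-hydroxypropan-2-yl}-3-[(2S,3S)-1-hydroxy-3,7-dimethyloct-6-en-2-yl]-5-methoxybenzoate F1. Double iodination (I2, PPh3, imidazole, CH2Cl2) should give methyl 4-{(2R)-1-[(tert-butyldimethylsilyl)oxy]-3-iodopropan-2-yl}-3-[(2S,3S)-1-iodo-3,7-dimethyloct-6-en-2-yl]-5-methoxybenzoate F2. Nickel-catalysed reductive cyclisation of the alkyl dihalide (NiI2, 4,4′-di-tert-butyl-2,2′-bipyridine, Zn, DMA, rt) then forms the same C6–C7 bond and comes back to the route at 12.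

Step 3. Aryl transfer from the ortho-substituted iodonium salt may be slow, or the β-branched enamine of citronellal may give poor facial selectivity. The fallback sets out from 2 and 4. Palladium-catalysed α-arylation of the aldehyde (Pd(OAc)2, rac-BINAP, Cs2CO3, dioxane, 80 °C; the C–I bond reacts before the triflate) should give methyl 3-[(3S)-3,7-dimethyl-1-oxooct-6-en-2-yl]-5-methoxy-4-[(trifluoromethylsulfonyl)oxy]benzoate F3 as a mixture of epimers at the α-carbon. Hydrogenation under dynamic kinetic resolution (RuCl2[(S)-SDP][(R,R)-DACH], KOtBu, iPrOH, H2) should reduce the racemising α-aryl aldehyde to one alcohol diastereomer and come back to the route at 6.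

Step 5. Transmetalation at the di-ortho-substituted triflate may be sluggish, letting protodeboronation of 8 or intramolecular C–O coupling of the free alcohol compete. The fallback sets out from 6 and inverts the polarity. Miyaura borylation (Pd(OAc)2, XPhos, B2pin2, KOAc, dioxane, 90 °C) should give methyl 3-[(2S,3S)-1-hydroxy-3,7-dimethyloct-6-en-2-yl]-5-methoxy-4-(4,4,5,5-tetramethyl-1,3,2-dioxaborolan-2-yl)benzoate F4. Suzuki coupling of this boronate with [(2-bromoprop-2-en-1-yl)oxy](tert-butyl)dimethylsilane F5 (from purchased 2-bromoprop-2-en-1-ol, TBSCl, imidazole) under Pd(OAc)2/SPhos, K3PO4 comes back to the route at 9.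

**Further compounds**

F1 | step 7 | methyl 4-{(2S)-1-[(tert-butyldimethylsilyl)oxy]-3-hydroxypropan-2-yl}-3-[(2S,3S)-1-hydroxy-3,7-dimethyloct-6-en-2-yl]-5-methoxybenzoate | OC[C@@H]([C@@H](C)CCC=C(C)C)c1cc(C(=O)OC)cc(OC)c1[C@@H](CO)CO[Si](C)(C)C(C)(C)C
F2 | step 7 | methyl 4-{(2R)-1-[(tert-butyldimethylsilyl)oxy]-3-iodopropan-2-yl}-3-[(2S,3S)-1-iodo-3,7-dimethyloct-6-en-2-yl]-5-methoxybenzoate | IC[C@@H]([C@@H](C)CCC=C(C)C)c1cc(C(=O)OC)cc(OC)c1[C@@H](CI)CO[Si](C)(C)C(C)(C)C
F3 | step 3 | methyl 3-[(3S)-3,7-dimethyl-1-oxooct-6-en-2-yl]-5-methoxy-4-[(trifluoromethylsulfonyl)oxy]benzoate (both C2 epimers) | O=CC([C@@H](C)CCC=C(C)C)c1cc(C(=O)OC)cc(OC)c1OS(=O)(=O)C(F)(F)F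
F4 | step 5 | methyl 3-[(2S,3S)-1-hydroxy-3,7-dimethyloct-6-en-2-yl]-5-methoxy-4-(4,4,5,5-tetramethyl-1,3,2-dioxaborolan-2-yl)benzoate | OC[C@@H]([C@@H](C)CCC=C(C)C)c1cc(C(=O)OC)cc(OC)c1B1OC(C)(C)C(C)(C)O1
F5 | step 5 | [(2-bromoprop-2-en-1-yl)oxy](tert-butyl)dimethylsilane | C=C(Br)CO[Si](C)(C)C(C)(C)C
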